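**Assumptions:** The target has no stereocentres (the SMILES contains none), so nothing needs to be set or protected against scrambling. The hydrogen sulfate is isolated as its ammonium salt and converted to the neutral acid in the last step, held cold because aryl hydrogen sulfates are acid-labile. 3,4-Bis(benzyloxy)benzaldehyde is taken as commercially available.

## Retrosynthesis
1. Target ⇒ 7,3',4'-tri-O-benzyl derivative of the target by hydrogenolysis and cation exchange. The sulfate comes from chemoselective sulfation of the only non-chelated phenol, 6-OH, since 5-OH is H-bonded to C4=O.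
2. The 5,6-diol comes from **new step: 5-O-hydrosilyl-directed Ir-catalysed C6–H borylation, then oxidation**. C6 is the only ortho C–H of O5 because C4a is quaternary, so C8 cannot compete.
3. 7,3',4'-Tri-O-benzylluteolin (5-OH free) comes from I2/DMSO oxidative cyclisation, which forms the pyranone C-ring, the only ring formed in the route, of a 2',6'-dihydroxychalcone. The symmetric 2',6'-diol has no regiochemical ambiguity.
4. The chalcone comes from Claisen–Schmidt condensation of 4'-O-benzylphloroacetophenone (from phloroacetophenone) with 3,4-bis(benzyloxy)benzaldehyde. Rings A and B are pre-formed aromatic building blocks.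

## Route

**Step 1**
Reactants: **1** 2',4',6'-trihydroxyacetophenone; **2** benzyl bromide
Product: **3** 4'-benzyloxy-2',6'-dihydroxyacetophenone
Conditions: BnBr (1.05 equiv), K2CO3 (1.1 equiv), KI (cat.), acetone, 50 °C, 12 h
Reagents that add atoms: benzyl bromide, BrCc1ccccc1 (adds the benzyl group)
Why: Williamson etherification; the 4-OH is the most acidic and only non-chelated phenol (the 2,6-OH are H-bonded to C=O), so mono-benzylation is selective, and the 2/6 symmetry means later ring closure is regio-unambiguous.

**Step 2**
Reactants: **3**; **4** 3,4-bis(benzyloxy)benzaldehyde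
Product: **5** (E)-1-(4-benzyloxy-2,6-dihydroxyphenyl)-3-[3,4-bis(benzyloxy)phenyl]prop-2-en-1-one
Conditions: KOH (4 equiv), EtOH/H2O, rt, 48 h; then aq. HCl to pH 3
Reagents that add atoms: none (aldehyde 4 is the coupling partner)
Why: Claisen–Schmidt (aldol) condensation; the extra base equivalents cover the two phenols, and the E-enone forms by dehydration.

**Step 3**
Reactants: **5**
Product: **6** 5-hydroxy-7,3',4'-tris(benzyloxy)flavone (7,3',4'-tri-O-benzylluteolin)
Conditions: I2 (0.2 equiv), DMSO, 130 °C, 2 h; aq. Na2S2O3 work-up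
Reagents that add atoms: none
Why: Iodine/DMSO oxidative cyclisation (oxa-Michael addition to the flavanone, then iodination/elimination) forms the C2=C3 flavone; the remaining 2',6'-OH becomes the chelated 5-OH.

**Step 4**
Reactants: **6**; **7** chlorodiethylsilane
Product: **8** 5-O-(diethylsilyl)-7,3',4'-tris(benzyloxy)flavone
Conditions: NaH (1.2 equiv), THF, 0 °C, then Et2SiHCl (1.5 equiv), 0 °C→rt, 1 h; filter through Celite under Ar and use crude
Reagents that add atoms: chlorodiethylsilane, CC[SiH](Cl)CC (adds the SiHEt2 group)
Why: Silylation of the chelated 5-phenoxide with a small chlorosilane gives the hydrosilyl ether directing group, and the peri C4=O orients the Si–H arm syn to C6.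

**Step 5**
Reactants: **8**; **9** bis(pinacolato)diboron
Product: **10** 6-Bpin-5-O-(diethylsilyl)-7,3',4'-tris(benzyloxy)flavone
Conditions: [Ir(cod)OMe]2 (2 mol%), Me4phen (4 mol%), B2pin2 (1.5 equiv), THF, 80 °C, 16 h, sealed tube
Reagents that add atoms: B2pin2, CC1(C)OB(OC1(C)C)B1OC(C)(C)C(C)(C)O1 (adds Bpin)
Why: Proposed new method: an Ir(Bpin)3/phenanthroline species undergoes Si–H oxidative addition with the 5-OSiHEt2 ether, and the resulting Ir–Si/Ir–C five-membered metallacycle can only reach C6 (the sole ortho C–H of O5, since C4a is quaternary), so C–B reductive elimination gives exclusive 6-borylation over C8, C3 and the B-ring; the closest known reaction is silyl-directed ortho C–H borylation of simple phenols, here extended to a peri-chelate-derived flavone 5-O-silyl ether flanked by a 7-OBn group, to form the C6–O precursor bond.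

**Step 6**
Reactants: **10**; **11** sodium perborate
Product: **12** 5,6-dihydroxy-7,3',4'-tris(benzyloxy)flavone
Conditions: NaH BO3·4H2O (5 equiv), THF/H2O 1:1, rt, 1 h, degassed, Ar; aq. NH4Cl quench to pH ~6; use promptly
Reagents that add atoms: sodium perborate, [Na+].OOB(O)[O-] (supplies the new C6–O oxygen)
Why: Mild perborate oxidation (Brown-type C–B oxidation, 1,2-aryl shift from B to O) converts Ar–Bpin to Ar–OH, and the aryl O–SiHEt2 hydrolyses in situ to free the 5-OH; the buffered pH avoids oxidation of the electron-rich 5,6-diol.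

**Step 7**
Reactants: **12**; **13** sulfur trioxide–trimethylamine complex
Product: **14** triethylammonium 5-hydroxy-7,3',4'-tris(benzyloxy)-4-oxo-flavon-6-yl sulfate
Conditions: SO3·NMe3 (3 equiv), Et3N (3 equiv), MeCN, 60 °C, 12 h; silica chromatography (CH2Cl2/MeOH)
Reagents that add atoms: SO3·NMe3, C[N+](C)(C)S(=O)(=O)[O-] (adds SO3); Et3N, CCN(CC)CC (stays as the Et3NH+ counter-ion)
Why: O-Sulfation with an amine–SO3 complex is selective for 6-OH, the only non-chelated free phenol, while the C4=O-H-bonded 5-OH is unreactive.

**Step 8**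
Reactants: **14**
Product: **15** triethylammonium 6-sulfate of 5,7,3',4'-tetrahydroxyflavone
Conditions: H2 (1 atm), 10% Pd/C, THF/MeOH 1:1, rt, 3 h (monitor to avoid C2=C3 reduction)
Reagents that add atoms: none (H2 adds only hydrogen)
Why: Catalytic hydrogenolysis removes all three benzyl ethers (O-debenzylation), while the aryl sulfate monoester and the flavone C2=C3 survive at short reaction time.

**Step 9**
Reactants: **15**
Product: **16** target (hydrogen sulfate)
Conditions: Dowex 50WX8 (H+ form), MeOH/H2O, 0 °C, 10 min; freeze-dry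
Reagents that add atoms: none (H+ replaces Et3NH+)
Why: Cation exchange replaces the ammonium counter-ion with H+, and the cold, short contact time avoids acid hydrolysis of the aryl sulfate.

## Compound list
1 | 2',4',6'-trihydroxyacetophenone | CC(=O)c1c(O)cc(O)cc1O | starting material
2 | benzyl bromide | BrCc1ccccc1 | starting material
3 | 4'-benzyloxy-2',6'-dihydroxyacetophenone | CC(=O)c1c(O)cc(OCc2ccccc2)cc1O | intermediate
4 | 3,4-bis(benzyloxy)benzaldehyde | O=Cc1ccc(OCc2ccccc2)c(OCc2ccccc2)c1 | starting material
5 | (E)-chalcone 1-(4-benzyloxy-2,6-dihydroxyphenyl)-3-[3,4-bis(benzyloxy)phenyl]propenone | O=C(/C=C/c1ccc(OCc2ccccc2)c(OCc2ccccc2)c1)c1c(O)cc(OCc2ccccc2)cc1O | intermediate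
6 | 5-hydroxy-7,3',4'-tris(benzyloxy)flavone | O=c1cc(-c2ccc(OCc3ccccc3)c(OCc3ccccc3)c2)oc2cc(OCc3ccccc3)cc(O)c12 | intermediate
7 | chlorodiethylsilane | CC[SiH](Cl)CC | starting material (reagent)
8 | 5-O-(diethylsilyl)-7,3',4'-tris(benzyloxy)flavone | O=c1cc(-c2ccc(OCc3ccccc3)c(OCc3ccccc3)c2)oc2cc(OCc3ccccc3)cc(O[SiH](CC)CC)c12 | intermediate
9 | bis(pinacolato)diboron | CC1(C)OB(OC1(C)C)B1OC(C)(C)C(C)(C)O1 | starting material (reagent)
10 | 6-Bpin-5-O-(diethylsilyl)-7,3',4'-tris(benzyloxy)flavone | O=c1cc(-c2ccc(OCc3ccccc3)c(OCc3ccccc3)c2)oc2cc(OCc3ccccc3)c(B3OC(C)(C)C(C)(C)O3)c(O[SiH](CC)CC)c12 | intermediate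
11 | sodium perborate | [Na+].OOB(O)[O-] | starting material (reagent)
12 | 5,6-dihydroxy-7,3',4'-tris(benzyloxy)flavone | O=c1cc(-c2ccc(OCc3ccccc3)c(OCc3ccccc3)c2)oc2cc(OCc3ccccc3)c(O)c(O)c12 | intermediate
13 | sulfur trioxide–trimethylamine | C[N+](C)(C)S(=O)(=O)[O-] | starting material (reagent)
14 | triethylammonium 6-sulfate of 12 | CC[NH+](CC)CC.O=c1cc(-c2ccc(OCc3ccccc3)c(OCc3ccccc3)c2)oc2cc(OCc3ccccc3)c(OS(=O)(=O)[O-])c(O)c12 | intermediate
15 | triethylammonium salt of the target | CC[NH+](CC)CC.O=c1cc(-c2ccc(O)c(O)c2)oc2cc(O)c(OS(=O)(=O)[O-])c(O)c12 | intermediate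
16 | target | O=c1cc(-c2ccc(O)c(O)c2)oc2cc(O)c(OS(=O)(=O)O)c(O)c12 | target

**Total steps:** 9. **Longest linear sequence:** 9 (compound 1 → 16).

## Three steps most likely to fail
1. **Step 5 (proposed new C6–H borylation).** Sterics from the flanking 7-OBn may slow directed borylation, and the 5-O–Si ether may be labile.
   Fallback: install the C6 oxygen before ring formation by the known Elbs persulfate oxidation. Start from 2-hydroxy-4,6-bis(benzyloxy)acetophenone (from 1 with 2 equiv BnBr). Treat with K2S2O8/NaOH at 0 °C to give the C5 (future C6) aryl sulfate para to the free OH. Then run Claisen–Schmidt with 4, I2/DMSO cyclisation, and hydrogenolysis, which replaces steps 4–7.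
2. **Step 7 (regioselective 6-sulfation).** The 5,6-diol 12 is air-sensitive, and sulfation may also occur at the chelated 5-OH.
   Fallback: hydrogenolyse 12 to 6-hydroxyluteolin and sulfate it biocatalytically with a recombinant arylsulfotransferase (p-nitrophenyl sulfate donor) or a flavonoid 6-sulfotransferase with PAPS, then purify by reverse-phase HPLC.
3. **Step 8 (hydrogenolysis).** Over-reduction of C2=C3 to a flavanone, or catalyst poisoning by the amine salt, could lower the yield.
   Fallback: remove the benzyl ethers with BCl3 and pentamethylbenzene as a cation scavenger in CH2Cl2 at −78 °C, a Lewis-acid debenzylation in place of hydrogenation, then carry out the cation exchange.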